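## The problem

The target is a methylene-bridged heterodimer. A hexasubstituted phloroglucinol ring A (benzofuran numbering O1, C2, C3, C3a, C4 to C7, C7a) is fused across C3a–C7a to a 2-isopropenyl-2,3-dihydrofuran (ring B) and tied through one CH2 at C5 to C3' of a 6-ethyl-4-hydroxy-5-methyl-2-pyrone (ring C). Every carbon of ring A is substituted, and its three oxygens have different fates: the C7a oxygen is the ring B ether, while the C4 and C6 oxygens are free phenols flanking the bridge. A side chain at C3a can close onto the oxygen at C7a or at C4, and symmetric phloroglucinol offers no way to choose, so the oxygens must be told apart before ring B is made. The two stereocentres, C2 (S) and the alpha carbon (S) of the 2-methylbutanoyl group at C7, are too far apart to control each other; one is set by a reagent and the other is bought. The isopropenyl group excludes hydrogenolysis and strong electrophiles, the allylic aryl ether at C2 ionises under acid, the alpha stereocentre of the aryl ketone epimerises under equilibrating base, and the free acylphloroglucinol with its bridge is air and acid sensitive and should appear last. The enabling feature is the ring A pattern read from C7a: OH, alkyl (C3a), O (C4), H (C5), O (C6), H (C7). A vinylketene and an oxygenated alkyne deliver exactly this pattern in a benzannulation, with the ketene oxygen as the one free hydroxyl next to the side chain.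

## Retrosynthesis

**Bridge.** Target 35 is cut at C5–CH2. The pieces are phloroglucinol 27, whose only free ring carbon is C5, and Mannich base 33, which releases the bridge carbon as the methylene pyrandione 34. Cutting CH2–C3' instead would require an aminomethyl phloroglucinol and is kept as a reserve. 33 comes from pyrone 31 and Eschenmoser's salt 32; 31 comes from malonyl dichloride 30 and silyl enol ether 29 of pentan-3-one 28. The forward step must alkylate carbon only, without acid, and leave both stereocentres alone.

**Ring B.** 27 is 26 without its two aryl silyl ethers. 26 is cut at O1–C2, giving carbinol 25, which closes by SN2 displacement with inversion. An oxidative cyclisation of a prenyl group would set C2 at the same stage but gives a hydroxyisopropyl group that must then be dehydrated; displacement gives the isopropenyl group directly. The closure is unambiguous only if the C7a hydroxyl alone is free, so 25 is drawn from 24 by removing the alkyl triethylsilyl ether while the aryl triisopropylsilyl ethers stay.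

**Acyl group.** 24 is cut at C7–C(=O). Friedel–Crafts acylation is ruled out by the silyl ethers and the alkene. Instead the acyl group is carried on the C7a oxygen as ester 22 and moved to C7 through aryllithium 23 (anionic ortho-Fries shift). 22 comes from bromophenol 20 and (S)-2-methylbutanoic acid 21; 20 comes from phenol 19 by ortho bromination. The free phenol thus directs the halogen, delivers the acyl group and is released again for ring B. The forward step needs halogen–lithium exchange to outrun attack on, or enolisation of, the ester.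

**Ring A (key cut).** 19 is cut at C7a–C3a, C4–C5 and C7a–C7, giving 3-siloxycyclobutenone 14 and siloxyalkyne 8. Building on phloroglucinol would leave the three oxygens equivalent; this cut differentiates them as the ring forms, and the C2 stereocentre precursor is already in the alkyne. The precursors are a four-carbon and a two-carbon unit. The forward reaction needs only a regiospecific ketene–alkyne union.

**Siloxyalkyne.** 8 comes from terminal alkyne 5 by oxidation of acetylide 6 to ynolate 7 and O-silylation. 5 is the silyl ether of carbinol 4, made by catalytic asymmetric propargylation of methacrolein 1 with allenylboronate 2 (through borate 3). This is the only step that creates a stereocentre by reagent control.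

**Cyclobutenone.** 14 is the silyl enol ether of cyclobutane-1,3-dione 13, obtained by hydrolysis of 3-ethoxycyclobutenone 12. 12 is the (2+2) adduct of ethoxyacetylene 9 with ketene 11, generated from acetyl chloride 10.

## Roads not taken

**Alternative 1:** The cut is O1–C2, made last and by an enzyme. A cytochrome P450 prenylphenol cyclase with O2 and NADPH would oxidise the prenyl double bond of the unprotected prenylated dimer A2 and join the C7a oxygen to C2, giving the hydroxyisopropyl dihydrobenzofuran A1.
- Merits: A2 is a few steps from an acylphloroglucinol (prenylation, methylene coupling), no protecting groups are needed, and the enzyme would decide both which phenol closes and the configuration at C2. In step count this road is clearly better.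
- Weak points: a cyclase must exist that accepts a substrate carrying the bulky pyrone arm and picks the C7a oxygen over the equivalent-looking C4 oxygen. A1 is also a hydrate of the target, and dehydrating the tertiary alcohol to the 1,1-disubstituted alkene tends to give the isopropylidene isomer or open the ring.
- Comparison: the chosen plan is longer, but every step is a known laboratory reaction with predictable regiochemistry, and it delivers the isopropenyl group at the right oxidation level.

**Alternative 2:** The cut is C6–C7, with the arene made last. The dianion of dihydrofuran ketoester A4 would attack its ester carbonyl with the C7 methylene (Claisen condensation) and aromatise to A3, which is the same compound as 27.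
- Merits: O1 and C2 are in place from the start, so no phenol has to be differentiated; no silyl ethers, bromination or acyl shift are needed; and the road joins the chosen one at 27.
- Weak points: the ketone of A4 has a second alpha proton at the (S) stereocentre, so dianion formation risks epimerisation. The 2-alkyl-3-acyl-4,5-dihydrofuran can open by beta-elimination of O1 under strong base, which destroys C2. A4 itself needs a multistep assembly.
- Comparison: if A4 were easy to make and base-stable, this road would reach 27 in fewer operations on ring A. The chosen plan exposes the alpha stereocentre to strong base in only one low-temperature step and keeps C2 as a protected carbinol until ring A is complete.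

**Alternative 3:** The cuts are C3'–C4' and O1'–C2', building ring C last. Dihydrocoumarin A6 (C4 oxygen and C5 tied by a CH2CH2C(=O) lactone) is converted into ketene silyl acetal A7, which undergoes (4+2) cycloaddition with acylketene A9 released from dioxinone A8. Collapse of the orthoester frees the C4 phenol and gives A5, the C6 silyl ether of the target.
- Merits: the bridge carbon is fixed before the pyrone exists, so symmetric dimers cannot form, and pyrone formation and phenol release are one event. In cross-selectivity of the last carbon–carbon bond this road is better.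
- Weak points: A6 must be built on the fully substituted, acid-sensitive dihydrobenzofuran, with C4 and C6 oxygens again differentiated. Enolising the lactone competes with enolising the aryl ketone, which threatens the alpha stereocentre. A9 needs temperatures above 100 °C, and A5 still has to be desilylated.
- Comparison: this road does not solve the ring A problem; it presupposes it. The chosen plan answers the dimer risk with a preformed Mannich base and one coupling step from 27.

Key step: step 7

Assumption: (R)-TRIP is taken to give the (R)-carbinol 4 by analogy with aryl and alkenyl aldehydes (the isopropenyl group plays the part of the aryl group); if the opposite sense were found, (S)-TRIP would be used.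

## Route

Step 1
Reactants: 1 methacrolein; 2 allenylboronic acid pinacol ester
Product: 4 (3R)-2-methylhex-1-en-5-yn-3-ol, via O-boryl ether 3 (not isolated)
Conditions: (R)-TRIP [(R)-3,3'-bis(2,4,6-triisopropylphenyl)-1,1'-binaphthyl-2,2'-diyl hydrogen phosphate] 10 mol%, 4 Å MS, PhMe, −20 °C; aq. NaHCO3
Reagents that add atoms: none
Why: Chiral phosphoric acid-catalysed propargylboration; the allenylboronate adds through a closed six-membered SE2' transition state held by the catalyst, which selects the aldehyde face and sets C3 as (R); borate 3 is hydrolysed on work-up and the volatile carbinol is carried on in solution.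

Step 2
Reactants: 4 (3R)-2-methylhex-1-en-5-yn-3-ol
Product: 5 triethyl{[(3R)-2-methylhex-1-en-5-yn-3-yl]oxy}silane
Conditions: Et3SiCl, imidazole, DMF, 0 °C → rt
Reagents that add atoms: chlorotriethylsilane, CC[Si](Cl)(CC)CC
Why: Standard silylation of a secondary alcohol; the triethylsilyl ether survives organolithiums and heat and can later be removed by mild acid in the presence of aryl triisopropylsilyl ethers.

Step 3
Reactants: 5 triethyl{[(3R)-2-methylhex-1-en-5-yn-3-yl]oxy}silane
Product: 8 triethyl{[(3R)-2-methyl-6-(triisopropylsilyloxy)hex-1-en-5-yn-3-yl]oxy}silane, via lithium acetylide 6 (not isolated), via lithium ynolate 7 (not isolated)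
Conditions: n-BuLi, THF, −78 °C; LiOOtBu (from t-BuOOH and LiN(SiMe3)2), −78 → 0 °C; iPr3SiOTf, −78 °C → rt
Reagents that add atoms: tert-butyl hydroperoxide, CC(C)(C)OO; triisopropylsilyl triflate, CC(C)[Si](OS(=O)(=O)C(F)(F)F)(C(C)C)C(C)C
Why: Oxidation of a lithium acetylide by lithium tert-butyl peroxide (oxygen transfer with loss of LiOtBu) gives the ynolate, and the bulky silyl triflate silylates it on oxygen to give the siloxyalkyne, not the silylketene; the silyl ether and alkene are inert.

Step 4
Reactants: 9 ethoxyacetylene; 10 acetyl chloride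
Product: 12 3-ethoxycyclobut-2-en-1-one, via ketene 11 (not isolated)
Conditions: Et3N, Et2O, 0 °C → rt (9 in excess)
Reagents that add atoms: none
Why: Dehydrochlorination gives ketene, which is trapped in a thermal (2+2) cycloaddition by the electron-rich ynol ether; the nucleophilic alkyne carbon bonds to the ketene carbonyl carbon, which places the ethoxy group at C3.

Step 5
Reactants: 12 3-ethoxycyclobut-2-en-1-one
Product: 13 cyclobutane-1,3-dione
Conditions: 1 M aq. HCl, THF, 0 °C → rt; evaporation
Reagents that add atoms: water, O
Why: Acid hydrolysis of a vinylogous ester by addition of water at C3 and loss of ethanol; the dione is a known, isolable solid.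

Step 6
Reactants: 13 cyclobutane-1,3-dione
Product: 14 3-(triisopropylsilyloxy)cyclobut-2-en-1-one
Conditions: iPr3SiOTf, Et3N, CH2Cl2, −78 → 0 °C
Reagents that add atoms: triisopropylsilyl triflate, CC(C)[Si](OS(=O)(=O)C(F)(F)F)(C(C)C)C(C)C
Why: O-silylation of the enol of a cyclic 1,3-dione to the beta-silyloxy enone; both carbonyls are equivalent, so only one product can form.

Step 7
Reactants: 14 3-(triisopropylsilyloxy)cyclobut-2-en-1-one; 8 triethyl{[(3R)-2-methyl-6-(triisopropylsilyloxy)hex-1-en-5-yn-3-yl]oxy}silane
Product: 19 2-[(2R)-3-methyl-2-(triethylsilyloxy)but-3-enyl]-3,5-bis(triisopropylsilyloxy)phenol, via siloxy vinylketene 15 (not isolated), via 4-vinylcyclobutenone 16 (not isolated), via dienylketene 17 (not isolated), via cyclohexadienone 18 (not isolated)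
Conditions: PhMe, 80 °C then 110 °C, sealed tube, 14 (1.3 equiv)
Reagents that add atoms: none
Why: Danheiser benzannulation of a cyclobutenone with a siloxyalkyne, the known route to resorcinol monosilyl ethers, run here with a 3-siloxy partner so that a phloroglucinol results. Heating opens 14 by 4π electrocyclic ring opening to the siloxy vinylketene 15. The ketene C=C adds the alkyne in a (2+2) cycloaddition in which the alkyl-bearing, nucleophilic carbon of 8 bonds to the ketene carbonyl carbon (C7a–C3a) and the oxygen-bearing carbon to the ketene alpha carbon (C4–C5), giving 16 as a mixture of epimers at its one sp3 ring carbon, which is later lost. 16 opens again (4π) to dienylketene 17, and ring A closes by thermal 6π electrocyclisation between the ketene carbon and the vinyl terminus (C7a–C7) to dienone 18, which tautomerises to phenol 19. No stereocentre is created in 19, and the silylated carbinol is a spectator under these neutral conditions. The selectivity needed is the orientation of the ketene–alkyne union; it is secured by the polarisation of the siloxyalkyne (carbon remote from oxygen nucleophilic) and of the ketene (carbonyl carbon electrophilic), which places hydroxyl, side chain and silyloxy group in the 1,2,3 order. The ketene oxygen is therefore the only free hydroxyl (C7a), and the C4 and C6 oxygens arrive as triisopropylsilyl ethers.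

Step 8
Reactants: 19 2-[(2R)-3-methyl-2-(triethylsilyloxy)but-3-enyl]-3,5-bis(triisopropylsilyloxy)phenol
Product: 20 2-bromo-6-[(2R)-3-methyl-2-(triethylsilyloxy)but-3-enyl]-3,5-bis(triisopropylsilyloxy)phenol
Conditions: NBS (1.0 equiv), iPr2NH (10 mol%), CH2Cl2, −78 → −40 °C
Reagents that add atoms: N-bromosuccinimide, O=C1CCC(=O)N1Br
Why: Amine-mediated ortho bromination of a phenol; the position para to the hydroxyl lies between two triisopropylsilyloxy groups and is shielded, so the one ortho position (C7) should react, and the very electron-rich arene outcompetes the alkene.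

Step 9
Reactants: 20 2-bromo-6-[(2R)-3-methyl-2-(triethylsilyloxy)but-3-enyl]-3,5-bis(triisopropylsilyloxy)phenol; 21 (S)-2-methylbutanoic acid
Product: 22 2-bromo-6-[(2R)-3-methyl-2-(triethylsilyloxy)but-3-enyl]-3,5-bis(triisopropylsilyloxy)phenyl (2S)-2-methylbutanoate
Conditions: DCC, DMAP (cat.), CH2Cl2, 0 °C → rt
Reagents that add atoms: none
Why: Steglich esterification of the only free hydroxyl; a simple alpha-alkyl acid is not expected to racemise under carbodiimide activation, so the (S) centre comes unchanged from the chiral pool.

Step 10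
Reactants: 22 2-bromo-6-[(2R)-3-methyl-2-(triethylsilyloxy)but-3-enyl]-3,5-bis(triisopropylsilyloxy)phenyl (2S)-2-methylbutanoate
Product: 24 (2S)-1-{2-hydroxy-3-[(2R)-3-methyl-2-(triethylsilyloxy)but-3-enyl]-4,6-bis(triisopropylsilyloxy)phenyl}-2-methylbutan-1-one, via aryllithium 23 (not isolated)
Conditions: t-BuLi (2.0 equiv), THF/Et2O, −95 → −78 °C; AcOH, −78 °C
Reagents that add atoms: none
Why: Halogen–lithium exchange followed by anionic ortho-Fries (1,3 O to C acyl) shift, known for ortho-bromoaryl esters; the aryllithium attacks its neighbouring ester carbonyl intramolecularly at low temperature, and the resulting chelated lithium phenoxide is quenched cold to keep the alpha stereocentre intact.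

Step 11
Reactants: 24 (2S)-1-{2-hydroxy-3-[(2R)-3-methyl-2-(triethylsilyloxy)but-3-enyl]-4,6-bis(triisopropylsilyloxy)phenyl}-2-methylbutan-1-one
Product: 25 (2S)-1-{2-hydroxy-3-[(2R)-2-hydroxy-3-methylbut-3-enyl]-4,6-bis(triisopropylsilyloxy)phenyl}-2-methylbutan-1-one
Conditions: PPTS (cat.), MeOH/CH2Cl2, 0 °C
Reagents that add atoms: none
Why: Mild acid methanolysis cleaves the alkyl triethylsilyl ether; aryl triisopropylsilyl ethers are stable to acid of this strength, and the conditions are too weak to ionise the allylic carbinol.

Step 12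
Reactants: 25 (2S)-1-{2-hydroxy-3-[(2R)-2-hydroxy-3-methylbut-3-enyl]-4,6-bis(triisopropylsilyloxy)phenyl}-2-methylbutan-1-one
Product: 26 (2S)-2-methyl-1-[(2S)-2-(prop-1-en-2-yl)-4,6-bis(triisopropylsilyloxy)-2,3-dihydro-1-benzofuran-7-yl]butan-1-one
Conditions: PPh3, DIAD, THF, 0 °C → rt
Reagents that add atoms: none
Why: Intramolecular Mitsunobu etherification; the carbinol activated by the PPh3/DIAD pair is displaced by the C7a phenoxide in a 5-exo-tet SN2 closure that inverts the (R)-carbinol to (S)-C2, and since only the C7a oxygen is free the isomeric ring through the C4 oxygen cannot form.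

Step 13
Reactants: 26 (2S)-2-methyl-1-[(2S)-2-(prop-1-en-2-yl)-4,6-bis(triisopropylsilyloxy)-2,3-dihydro-1-benzofuran-7-yl]butan-1-one
Product: 27 (2S)-1-[(2S)-4,6-dihydroxy-2-(prop-1-en-2-yl)-2,3-dihydro-1-benzofuran-7-yl]-2-methylbutan-1-one
Conditions: TBAF (2.2 equiv), AcOH (2.2 equiv), THF, 0 °C, argon
Reagents that add atoms: none
Why: Fluoride cleavage of aryl silyl ethers; buffering with acetic acid keeps the medium from enolising the aryl ketone, so the alpha stereocentre and the allylic aryl ether at C2 are untouched.

Step 14
Reactants: 28 pentan-3-one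
Product: 29 3-(trimethylsilyloxy)pent-2-ene
Conditions: Me3SiOTf, Et3N, CH2Cl2, 0 °C
Reagents that add atoms: trimethylsilyl triflate, C[Si](C)(C)OS(=O)(=O)C(F)(F)F
Why: Soft enolisation and O-silylation of a symmetric ketone; only one regioisomer exists and the E/Z mixture is irrelevant for the next step.

Step 15
Reactants: 29 3-(trimethylsilyloxy)pent-2-ene; 30 malonyl dichloride
Product: 31 6-ethyl-4-hydroxy-5-methyl-2H-pyran-2-one
Conditions: Et2O, −78 °C → rt
Reagents that add atoms: none
Why: Known pyrone synthesis from silyl enol ethers and malonyl dichloride; C-acylation at the enol ether carbon gives a 3,5-dioxo acid chloride whose enol oxygen closes the lactone, so the ketone ethyl and alpha methyl end up at C6 and C5.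

Step 16
Reactants: 31 6-ethyl-4-hydroxy-5-methyl-2H-pyran-2-one; 32 N,N-dimethylmethyleneiminium iodide (Eschenmoser's salt)
Product: 33 3-[(dimethylamino)methyl]-6-ethyl-4-hydroxy-5-methyl-2H-pyran-2-one
Conditions: Et3N (1 equiv), CH2Cl2, 0 °C → rt
Reagents that add atoms: none
Why: Mannich aminomethylation at C3, the nucleophilic carbon between the lactone carbonyl and the enolic hydroxyl; the preformed iminium salt avoids free formaldehyde and with it the symmetric methylene-bis-pyrone.

Step 17
Reactants: 33 3-[(dimethylamino)methyl]-6-ethyl-4-hydroxy-5-methyl-2H-pyran-2-one; 27 (2S)-1-[(2S)-4,6-dihydroxy-2-(prop-1-en-2-yl)-2,3-dihydro-1-benzofuran-7-yl]-2-methylbutan-1-one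
Product: 35 6-ethyl-4-hydroxy-3-({(2S)-4,6-dihydroxy-7-[(2S)-2-methylbutanoyl]-2-(prop-1-en-2-yl)-2,3-dihydro-1-benzofuran-5-yl}methyl)-5-methyl-2H-pyran-2-one, via methylene pyrandione 34 (not isolated)
Conditions: 1,4-dioxane, 80 °C, argon
Reagents that add atoms: none
Why: Thermal loss of dimethylamine from the Mannich base gives the pyrone quinone methide 34, which is captured by C5, the only unsubstituted and most nucleophilic carbon of the phloroglucinol, by conjugate addition and re-aromatisation; the medium is neutral to weakly basic, so neither stereocentre nor the isopropenyl group is at risk.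

## Compound list

1 | methacrolein (2-methylprop-2-enal) | C=C(C)C=O | starting material
2 | allenylboronic acid pinacol ester (4,4,5,5-tetramethyl-2-(propa-1,2-dienyl)-1,3,2-dioxaborolane) | C=C=CB1OC(C)(C)C(C)(C)O1 | starting material
3 | 4,4,5,5-tetramethyl-2-{[(3R)-2-methylhex-1-en-5-yn-3-yl]oxy}-1,3,2-dioxaborolane | C=C(C)[C@H](OB1OC(C)(C)C(C)(C)O1)CC#C | intermediate
4 | (3R)-2-methylhex-1-en-5-yn-3-ol | C=C(C)[C@H](O)CC#C | intermediate
5 | triethyl{[(3R)-2-methylhex-1-en-5-yn-3-yl]oxy}silane | C=C(C)[C@H](O[Si](CC)(CC)CC)CC#C | intermediate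
6 | [(4R)-5-methyl-4-(triethylsilyloxy)hex-5-en-1-ynyl]lithium | C=C(C)[C@H](O[Si](CC)(CC)CC)CC#C[Li] | intermediate
7 | lithium (4R)-5-methyl-4-(triethylsilyloxy)hex-5-en-1-yn-1-olate | C=C(C)[C@H](O[Si](CC)(CC)CC)CC#C[O-].[Li+] | intermediate
8 | triethyl{[(3R)-2-methyl-6-(triisopropylsilyloxy)hex-1-en-5-yn-3-yl]oxy}silane | C=C(C)[C@H](O[Si](CC)(CC)CC)CC#CO[Si](C(C)C)(C(C)C)C(C)C | intermediate
9 | ethoxyacetylene | CCOC#C | starting material
10 | acetyl chloride | CC(=O)Cl | starting material
11 | ketene | C=C=O | intermediate
12 | 3-ethoxycyclobut-2-en-1-one | CCOC1=CC(=O)C1 | intermediate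
13 | cyclobutane-1,3-dione | O=C1CC(=O)C1 | intermediate
14 | 3-(triisopropylsilyloxy)cyclobut-2-en-1-one | O=C1C=C(O[Si](C(C)C)(C(C)C)C(C)C)C1 | intermediate
15 | 3-(triisopropylsilyloxy)buta-1,3-dien-1-one | C=C(O[Si](C(C)C)(C(C)C)C(C)C)C=C=O | intermediate
16 | 2-[(2R)-3-methyl-2-(triethylsilyloxy)but-3-enyl]-3-(triisopropylsilyloxy)-4-[1-(triisopropylsilyloxy)ethenyl]cyclobut-2-en-1-one (both epimers at ring C4) | C=C(C)[C@H](O[Si](CC)(CC)CC)CC1=C(O[Si](C(C)C)(C(C)C)C(C)C)C(C(=C)O[Si](C(C)C)(C(C)C)C(C)C)C1=O | intermediate
17 | (3E)-2-[(2R)-3-methyl-2-(triethylsilyloxy)but-3-enyl]-3,5-bis(triisopropylsilyloxy)hexa-1,3,5-trien-1-one (ketene carbon and C5 cis) | C=C(C)[C@H](O[Si](CC)(CC)CC)CC(=C=O)/C(O[Si](C(C)C)(C(C)C)C(C)C)=C\C(=C)O[Si](C(C)C)(C(C)C)C(C)C | intermediate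
18 | 2-[(2R)-3-methyl-2-(triethylsilyloxy)but-3-enyl]-3,5-bis(triisopropylsilyloxy)cyclohexa-2,4-dien-1-one | C=C(C)[C@H](O[Si](CC)(CC)CC)CC1=C(O[Si](C(C)C)(C(C)C)C(C)C)C=C(O[Si](C(C)C)(C(C)C)C(C)C)CC1=O | intermediate
19 | 2-[(2R)-3-methyl-2-(triethylsilyloxy)but-3-enyl]-3,5-bis(triisopropylsilyloxy)phenol | C=C(C)[C@H](O[Si](CC)(CC)CC)Cc1c(O)cc(O[Si](C(C)C)(C(C)C)C(C)C)cc1O[Si](C(C)C)(C(C)C)C(C)C | intermediate
20 | 2-bromo-6-[(2R)-3-methyl-2-(triethylsilyloxy)but-3-enyl]-3,5-bis(triisopropylsilyloxy)phenol | C=C(C)[C@H](O[Si](CC)(CC)CC)Cc1c(O)c(Br)c(O[Si](C(C)C)(C(C)C)C(C)C)cc1O[Si](C(C)C)(C(C)C)C(C)C | intermediate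
21 | (S)-2-methylbutanoic acid | CC[C@H](C)C(=O)O | starting material
22 | 2-bromo-6-[(2R)-3-methyl-2-(triethylsilyloxy)but-3-enyl]-3,5-bis(triisopropylsilyloxy)phenyl (2S)-2-methylbutanoate | C=C(C)[C@H](O[Si](CC)(CC)CC)Cc1c(OC(=O)[C@@H](C)CC)c(Br)c(O[Si](C(C)C)(C(C)C)C(C)C)cc1O[Si](C(C)C)(C(C)C)C(C)C | intermediate
23 | 2-lithio analogue of 22 (lithium in place of bromine) | C=C(C)[C@H](O[Si](CC)(CC)CC)Cc1c(OC(=O)[C@@H](C)CC)c([Li])c(O[Si](C(C)C)(C(C)C)C(C)C)cc1O[Si](C(C)C)(C(C)C)C(C)C | intermediate
24 | (2S)-1-{2-hydroxy-3-[(2R)-3-methyl-2-(triethylsilyloxy)but-3-enyl]-4,6-bis(triisopropylsilyloxy)phenyl}-2-methylbutan-1-one | C=C(C)[C@H](O[Si](CC)(CC)CC)Cc1c(O)c(C(=O)[C@@H](C)CC)c(O[Si](C(C)C)(C(C)C)C(C)C)cc1O[Si](C(C)C)(C(C)C)C(C)C | intermediate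
25 | (2S)-1-{2-hydroxy-3-[(2R)-2-hydroxy-3-methylbut-3-enyl]-4,6-bis(triisopropylsilyloxy)phenyl}-2-methylbutan-1-one | C=C(C)[C@H](O)Cc1c(O)c(C(=O)[C@@H](C)CC)c(O[Si](C(C)C)(C(C)C)C(C)C)cc1O[Si](C(C)C)(C(C)C)C(C)C | intermediate
26 | (2S)-2-methyl-1-[(2S)-2-(prop-1-en-2-yl)-4,6-bis(triisopropylsilyloxy)-2,3-dihydro-1-benzofuran-7-yl]butan-1-one | C=C(C)[C@@H]1Cc2c(O[Si](C(C)C)(C(C)C)C(C)C)cc(O[Si](C(C)C)(C(C)C)C(C)C)c(C(=O)[C@@H](C)CC)c2O1 | intermediate
27 | (2S)-1-[(2S)-4,6-dihydroxy-2-(prop-1-en-2-yl)-2,3-dihydro-1-benzofuran-7-yl]-2-methylbutan-1-one | C=C(C)[C@@H]1Cc2c(O)cc(O)c(C(=O)[C@@H](C)CC)c2O1 | intermediate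
28 | pentan-3-one | CCC(=O)CC | starting material
29 | 3-(trimethylsilyloxy)pent-2-ene (E/Z mixture) | CC=C(CC)O[Si](C)(C)C | intermediate
30 | malonyl dichloride | O=C(Cl)CC(=O)Cl | starting material
31 | 6-ethyl-4-hydroxy-5-methyl-2H-pyran-2-one | CCc1oc(=O)cc(O)c1C | intermediate
32 | N,N-dimethylmethyleneiminium iodide (Eschenmoser's salt) | C=[N+](C)C.[I-] | starting material
33 | 3-[(dimethylamino)methyl]-6-ethyl-4-hydroxy-5-methyl-2H-pyran-2-one | CCc1oc(=O)c(CN(C)C)c(O)c1C | intermediate
34 | 6-ethyl-5-methyl-3-methylidene-2H-pyran-2,4(3H)-dione | CCC1=C(C)C(=O)C(=C)C(=O)O1 | intermediate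
35 | 6-ethyl-4-hydroxy-3-({(2S)-4,6-dihydroxy-7-[(2S)-2-methylbutanoyl]-2-(prop-1-en-2-yl)-2,3-dihydro-1-benzofuran-5-yl}methyl)-5-methyl-2H-pyran-2-one (CNP0261501.1) | C=C(C)[C@@H]1Cc2c(O)c(Cc3c(O)c(C)c(CC)oc3=O)c(O)c(C(=O)[C@@H](C)CC)c2O1 | target

## Step count and least certain steps

Total: 17 steps. Longest linear sequence: 11 steps (steps 1, 2, 3, 7, 8, 9, 10, 11, 12, 13, 17; the branch through steps 4, 5, 6 is equally long).

**Step 7 (key step).** The likely failure is that ring opening of the vinylogous silyl ester 14 is slow at temperatures the siloxyalkyne tolerates. Then rearrangement of 8 to a silylketene, self-condensation of the vinylketene, or acylation of the product phenol by the vinylketene would take over.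
Fallback: the same vinylketene is generated photochemically at room temperature, as in the second-generation form of the benzannulation. It sets out from 8 and returns at 19. Butane-2,3-dione F1 is monosilylated (iPr3SiOTf, Et3N) to 3-(triisopropylsilyloxy)but-3-en-2-one F2. Its lithium enolate (LiN(SiMe3)2) is trifluoroacetylated with trifluoroethyl trifluoroacetate to 1,1,1-trifluoro-5-(triisopropylsilyloxy)hex-5-ene-2,4-dione F3. Detrifluoroacetylative diazo transfer (MsN3, Et3N, water, MeCN) gives 1-diazo-3-(triisopropylsilyloxy)but-3-en-2-one F4. Irradiation of F4 with 8 induces Wolff rearrangement to 15, which is trapped to 16; brief warming to 80 °C then carries 16 through 17 and 18 to 19.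

**Step 10.** The likely failure is erosion of configuration at the alpha carbon, through enolisation of the ester or of the freshly formed ketone by the organolithium, together with direct attack of t-BuLi on the ester or silyl migration from the neighbouring oxygen to the lithiated carbon.
Fallback: intermolecular acylation through a stable tetrahedral chelate. It sets out from 20 and 21 and returns at 24. Acid 21 is converted (carbonyldiimidazole, N,O-dimethylhydroxylamine hydrochloride) into (2S)-N-methoxy-N,2-dimethylbutanamide F5. Bromophenol 20 is deprotonated with MeLi and exchanged with t-BuLi to the lithium 2-lithiophenoxide F6, which adds to F5. The N-methoxy-N-methyl hemiaminal chelate persists until the acidic quench, so no ketone is exposed to base, and work-up gives 24.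

**Step 12.** The likely failure is ionisation of the activated allylic carbinol, with partial loss of configuration at C2 or allylic transposition, or elimination to the aryl-conjugated diene, favoured by the hindered and hydrogen-bonded phenol.
Fallback: catalyst-controlled allylic etherification. It sets out from 25 and returns at 26. The carbinol of 25 is converted (ClCO2Me, pyridine, low temperature; the chelated, doubly flanked phenol should stay free) into the methyl carbonate F7. Zerovalent palladium from Pd2(dba)3·CHCl3 with the DACH-phenyl Trost ligand, in the enantiomeric form that leads to (S)-C2, ionises F7 to the pi-allyl complex. The phenoxide closes the five-membered ring at the internal carbon under ligand control, independent of the configuration of the carbonate.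

**Step 17.** The likely failure is exchange of the methylene unit, giving symmetric methylene-bis-pyrone or bis-phloroglucinol, or oligomerisation of 34 before capture by the hindered C5.
Fallback: the roles are reversed. It sets out from 27, 32 and 31 and returns at 35. Phloroglucinol 27 is aminomethylated at C5 with 32 to (2S)-1-[(2S)-5-[(dimethylamino)methyl]-4,6-dihydroxy-2-(prop-1-en-2-yl)-2,3-dihydro-1-benzofuran-7-yl]-2-methylbutan-1-one F8. Warming F8 with pyrone 31 releases the ortho-quinone methide of ring A, which is captured by C3 of the pyrone.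

**Step 1.** The likely failure is insufficient facial discrimination for this small alpha-branched enal, together with loss of the volatile carbinol on isolation.
Fallback: racemate and kinetic resolution. It sets out from 1 and returns at 4. Zinc-mediated Barbier propargylation of 1 with propargyl bromide gives racemic 2-methylhex-1-en-5-yn-3-ol F9. Sharpless kinetic resolution (Ti(OiPr)4, L-(+)-diisopropyl tartrate, t-BuOOH 0.6 equiv, 4 Å MS, CH2Cl2, −20 °C) is expected to epoxidise the (S)-enantiomer to (1S)-1-[(2R)-2-methyloxiran-2-yl]but-3-yn-1-ol F10 and leave (R)-4, which is separated and silylated as in step 2.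

## Further compounds

F1 | step 7 | butane-2,3-dione | CC(=O)C(C)=O
F2 | step 7 | 3-(triisopropylsilyloxy)but-3-en-2-one | CC(=O)C(=C)O[Si](C(C)C)(C(C)C)C(C)C
F3 | step 7 | 1,1,1-trifluoro-5-(triisopropylsilyloxy)hex-5-ene-2,4-dione | O=C(CC(=O)C(=C)O[Si](C(C)C)(C(C)C)C(C)C)C(F)(F)F
F4 | step 7 | 1-diazo-3-(triisopropylsilyloxy)but-3-en-2-one | C=C(O[Si](C(C)C)(C(C)C)C(C)C)C(=O)C=[N+]=[N-]
F5 | step 10 | (2S)-N-methoxy-N,2-dimethylbutanamide | CC[C@H](C)C(=O)N(C)OC
F6 | step 10 | lithium 2-lithio-6-[(2R)-3-methyl-2-(triethylsilyloxy)but-3-enyl]-3,5-bis(triisopropylsilyloxy)phenoxide | C=C(C)[C@H](O[Si](CC)(CC)CC)Cc1c(O[Li])c([Li])c(O[Si](C(C)C)(C(C)C)C(C)C)cc1O[Si](C(C)C)(C(C)C)C(C)C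
F7 | step 12 | (2R)-1-{2-hydroxy-3-[(2S)-2-methylbutanoyl]-4,6-bis(triisopropylsilyloxy)phenyl}-3-methylbut-3-en-2-yl methyl carbonate | C=C(C)[C@H](OC(=O)OC)Cc1c(O)c(C(=O)[C@@H](C)CC)c(O[Si](C(C)C)(C(C)C)C(C)C)cc1O[Si](C(C)C)(C(C)C)C(C)C
F8 | step 17 | (2S)-1-[(2S)-5-[(dimethylamino)methyl]-4,6-dihydroxy-2-(prop-1-en-2-yl)-2,3-dihydro-1-benzofuran-7-yl]-2-methylbutan-1-one | C=C(C)[C@@H]1Cc2c(O)c(CN(C)C)c(O)c(C(=O)[C@@H](C)CC)c2O1
F9 | step 1 | racemic 2-methylhex-1-en-5-yn-3-ol | C=C(C)C(O)CC#C
F10 | step 1 | (1S)-1-[(2R)-2-methyloxiran-2-yl]but-3-yn-1-ol | C[C@@]1(CO1)[C@@H](O)CC#C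
A1 | alternative 1 | 6-ethyl-4-hydroxy-3-({(2S)-4,6-dihydroxy-2-(2-hydroxypropan-2-yl)-7-[(2S)-2-methylbutanoyl]-2,3-dihydro-1-benzofuran-5-yl}methyl)-5-methyl-2H-pyran-2-one | CC(C)(O)[C@@H]1Cc2c(O)c(Cc3c(O)c(C)c(CC)oc3=O)c(O)c(C(=O)[C@@H](C)CC)c2O1
A2 | alternative 1 | 6-ethyl-4-hydroxy-5-methyl-3-({2,4,6-trihydroxy-3-[(2S)-2-methylbutanoyl]-5-(3-methylbut-2-enyl)phenyl}methyl)-2H-pyran-2-one | CC(C)=CCc1c(O)c(Cc2c(O)c(C)c(CC)oc2=O)c(O)c(C(=O)[C@@H](C)CC)c1O
A3 | alternative 2 | (2S)-1-[(2S)-4,6-dihydroxy-2-(prop-1-en-2-yl)-2,3-dihydro-1-benzofuran-7-yl]-2-methylbutan-1-one (identical with 27) | C=C(C)[C@@H]1Cc2c(O)cc(O)c(C(=O)[C@@H](C)CC)c2O1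
A4 | alternative 2 | methyl 3-{(5S)-2-[(3S)-3-methyl-2-oxopentyl]-5-(prop-1-en-2-yl)-4,5-dihydrofuran-3-yl}-3-oxopropanoate | C=C(C)[C@@H]1CC(C(=O)CC(=O)OC)=C(CC(=O)[C@@H](C)CC)O1
A5 | alternative 3 | C6 tert-butyldimethylsilyl ether of the target | C=C(C)[C@@H]1Cc2c(O)c(Cc3c(O)c(C)c(CC)oc3=O)c(O[Si](C)(C)C(C)(C)C)c(C(=O)[C@@H](C)CC)c2O1
A6 | alternative 3 | dihydrocoumarin in which the C4 oxygen and C5 of the (2S)-2-isopropenyl-7-[(2S)-2-methylbutanoyl]dihydrobenzofuran are joined by a CH2CH2C(=O) lactone, C6 oxygen as tert-butyldimethylsilyl ether | C=C(C)[C@@H]1Cc2c3OC(=O)CCc3c(O[Si](C)(C)C(C)(C)C)c(C(=O)[C@@H](C)CC)c2O1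
A7 | alternative 3 | tert-butyldimethylsilyl ketene acetal of A6 | C=C(C)[C@@H]1Cc2c3OC(O[Si](C)(C)C(C)(C)C)=CCc3c(O[Si](C)(C)C(C)(C)C)c(C(=O)[C@@H](C)CC)c2O1
A8 | alternative 3 | 6-ethyl-2,2,5-trimethyl-4H-1,3-dioxin-4-one | CCC1=C(C)C(=O)OC(C)(C)O1
A9 | alternative 3 | 2-methyl-3-oxopent-1-en-1-one (acylketene) | CCC(=O)C(C)=C=O
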